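**Retrosynthetic overview**

1. Numbering: ring C1 (C=O), C2 (allyl), C3, C4 (quaternary C–OMe), C5 (C–OMe), C6; side chain C7 (CH–CH3), C9 (ArCH2). The plan rests on the adjacent C4/C7 stereocentres: C9–C7–C4–C5 plus the C5 oxygen are folded into a five-membered γ-aryl-α-methoxy lactone ring (O–C5–C4–C7–C9), so that one C9 centre, erased later, steers C7 and then C4.
2. Dienone ring (the only carbocycle built, closed last): C2–C3 by intramolecular aldol condensation, C5–OMe by methoxide addition to the ynone C5≡C6–C1=O of an open-chain ynone aldehyde.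
3. Ynone aldehyde ⇐ acetylide at C5 (lactone carbonyl → acid → ester → aldehyde → dibromoalkene) + pent-4-enal (C1, C2, allyl); the lactone is opened and C9 deoxygenated by benzylic hydrogenolysis before any alkene exists.
4. Hydroxymethyl lactone ⇐ (5S)-butenolide + Me2CuLi + CH2O (C7–CH3 and C3–C4 bonds; no ring closed).
5. Butenolide ⇐ (S)-γ-aryl-γ-butyrolactone (α-hydroxylation, O-methylation, selenoxide elimination) ⇐ asymmetric transfer hydrogenation of the γ-keto ester from silylated acetovanillone and methyl bromoacetate.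

Key step: step 7

Remark: Ar = 4-(tert-butyldimethylsilyloxy)-3-methoxyphenyl throughout. Formaldehyde in step 7 is assumed to be the monomer, delivered as a cold THF solution from cracked paraformaldehyde. CIP descriptors were re-derived for each intermediate because substituent priorities at the quaternary carbon change along the route.

**Route**

Step 1
Reactants: 1 1-(4-hydroxy-3-methoxyphenyl)ethanone (acetovanillone)
Product: 2 1-[4-(tert-butyldimethylsilyloxy)-3-methoxyphenyl]ethanone
Conditions: tBuMe2SiCl, imidazole, DMF, rt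
Reagents that add atoms: tert-butyldimethylsilyl chloride, CC(C)(C)[Si](C)(C)Cl
Why: Imidazole-promoted O-silylation masks the acidic phenol before the enolate, cuprate and organolithium steps; no stereocentre is involved.

Step 2
Reactants: 2 1-[4-(tert-butyldimethylsilyloxy)-3-methoxyphenyl]ethanone; 3 methyl bromoacetate
Product: 5 methyl 4-Ar-4-oxobutanoate, via ketone lithium enolate 4 (not isolated)
Conditions: LiN(SiMe3)2, THF, −78 °C; then 3, −78 → 0 °C
Reagents that add atoms: none
Why: Enolate alkylation (SN2) should work because the aryl methyl ketone has a single enolisable position and the α-bromo ester is a reactive electrophile, giving the γ-keto ester.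

Step 3
Reactants: 5 methyl 4-Ar-4-oxobutanoate
Product: 7 (5S)-5-Ar-dihydrofuran-2(3H)-one, via hydroxy ester 6 (not isolated)
Conditions: RuCl(p-cymene)[(S,S)-TsDPEN] (1 mol%), HCO2H/Et3N (5:2), 40 °C; then PPTS (cat.), PhMe, 60 °C
Reagents that add atoms: none
Why: Noyori asymmetric transfer hydrogenation of the aryl ketone with the (S,S)-catalyst should deliver hydride to the face that gives the (S)-benzylic alcohol (aryl versus CH2 differentiation as for acetophenone), and lactonisation of the γ-hydroxy ester then fixes the C9 relay stereocentre in the ring.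

Step 4
Reactants: 7 (5S)-5-Ar-dihydrofuran-2(3H)-one
Product: 9 (3RS,5S)-5-Ar-3-hydroxydihydrofuran-2(3H)-one, via lactone sodium enolate 8 (not isolated)
Conditions: NaN(SiMe3)2, THF, −78 °C; then 2-(phenylsulfonyl)-3-phenyloxaziridine, −78 °C; NH4Cl aq
Reagents that add atoms: 2-(phenylsulfonyl)-3-phenyloxaziridine, O=S(=O)(N1OC1c1ccccc1)c1ccccc1
Why: Electrophilic α-hydroxylation of the lactone enolate by the N-sulfonyloxaziridine (oxygen transfer) is standard for γ-lactones; the new C3 centre forms as a mixture, which is harmless because C3 becomes sp2 in step 6, and C5 is not acidic here.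

Step 5
Reactants: 9 (3RS,5S)-5-Ar-3-hydroxydihydrofuran-2(3H)-one
Product: 10 (3RS,5S)-5-Ar-3-methoxydihydrofuran-2(3H)-one
Conditions: Ag2O, MeI, MeCN, rt → 40 °C, dark
Reagents that add atoms: iodomethane, CI
Why: Silver-oxide-mediated O-methylation (Williamson-type etherification) alkylates the α-hydroxy lactone without strong base, so neither the lactone nor C5 is disturbed.

Step 6
Reactants: 10 (3RS,5S)-5-Ar-3-methoxydihydrofuran-2(3H)-one
Product: 13 (5S)-5-Ar-3-methoxyfuran-2(5H)-one, via methoxy lactone lithium enolate 11 (not isolated), via selanyl lactone 12 (not isolated)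
Conditions: LiN(iPr)2, THF, −78 °C; PhSeBr; then NaIO4, NaHCO3, THF/MeOH/H2O, 0 °C → rt
Reagents that add atoms: none
Why: α-Selenenylation of the enolate followed by selenoxide syn-elimination, which can only take a C4 hydrogen, should give the endocyclic C3=C4 bond of the α-methoxybutenolide; periodate is used instead of peroxide so that no peroxyseleninic acid attacks the electron-rich alkene, and the near-neutral medium spares the base-sensitive C5–H.

Step 7
Reactants: 13 (5S)-5-Ar-3-methoxyfuran-2(5H)-one; 14 lithium dimethylcuprate; 15 formaldehyde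
Product: 17 (3S,4R,5S)-5-Ar-3-(hydroxymethyl)-3-methoxy-4-methyldihydrofuran-2(3H)-one, via methylated lactone lithium enolate 16 (not isolated)
Conditions: Me2CuLi (2 equiv, from MeLi and CuI), Et2O, −78 → −20 °C; then CH2O (monomer, THF solution, excess), −78 °C; NH4Cl/NH3 aq at −78 °C
Reagents that add atoms: none
Why: The cuprate forms a π-complex with the C3=C4 bond of 13 on the face away from the C5 aryl group, transfers methyl to C4 (C7 of the target) through a trivalent-copper β-adduct and leaves the lithium enolate 16 with methyl trans to aryl; monomeric formaldehyde then adds to the tetrasubstituted enolate carbon C3 (C4 of the target) from the face opposite the neighbouring methyl group (aldol addition), which sets hydroxymethyl trans and methoxy cis to methyl. The closest known reaction type is the tandem conjugate addition–enolate trapping (three-component coupling) of γ-substituted butenolides, in which both new substituents enter trans to their ring neighbours. No ring is closed; the C7–CH3 and C3–C4 bonds and the stereocentres C7 and C4 are formed. C7 is controlled by the C5 centre of the lactone (C9 of the target), and C4 by the newly set C7 centre. The step needs 1,4- over 1,2-addition, which the soft cuprate on a strained cis-enoate secures although the α-methoxy group makes the acceptor slower (hence excess cuprate and warming to −20 °C), and it needs the aldolate to survive, which the quench at −78 °C secures because the β-alkoxide on a quaternary α-carbon can revert by retro-aldol cleavage.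

Step 8
Reactants: 17 (3S,4R,5S)-5-Ar-3-(hydroxymethyl)-3-methoxy-4-methyldihydrofuran-2(3H)-one
Product: 18 (3S,4R,5S)-5-Ar-3-[(tert-butyldimethylsilyloxy)methyl]-3-methoxy-4-methyldihydrofuran-2(3H)-one
Conditions: tBuMe2SiCl, imidazole, DMF, rt
Reagents that add atoms: tert-butyldimethylsilyl chloride, CC(C)(C)[Si](C)(C)Cl
Why: O-Silylation of the primary alcohol blocks retro-aldol loss of formaldehyde and protects the future C3 oxygen through the reduction and organometallic steps.

Step 9
Reactants: 18 (3S,4R,5S)-5-Ar-3-[(tert-butyldimethylsilyloxy)methyl]-3-methoxy-4-methyldihydrofuran-2(3H)-one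
Product: 19 (2S,3R)-4-Ar-2-[(tert-butyldimethylsilyloxy)methyl]-2-methoxy-3-methylbutanoic acid
Conditions: H2 (1 atm), Pd/C, EtOAc/AcOH (10:1), rt
Reagents that add atoms: none
Why: Benzylic hydrogenolysis of the γ-aryl lactone C–O bond (carboxylate leaving group, electron-rich arene) erases the C9 stereocentre and opens the ring while no alkene is yet present; C7 and C4 are not touched.

Step 10
Reactants: 19 (2S,3R)-4-Ar-2-[(tert-butyldimethylsilyloxy)methyl]-2-methoxy-3-methylbutanoic acid
Product: 20 methyl (2S,3R)-4-Ar-2-[(tert-butyldimethylsilyloxy)methyl]-2-methoxy-3-methylbutanoate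
Conditions: Me3SiCHN2, MeOH/PhMe, 0 °C
Reagents that add atoms: trimethylsilyldiazomethane, C[Si](C)(C)C=[N+]=[N-]
Why: Diazoalkane esterification methylates the hindered α-quaternary acid under neutral conditions where acid-catalysed esterification would be slow.

Step 11
Reactants: 20 methyl (2S,3R)-4-Ar-2-[(tert-butyldimethylsilyloxy)methyl]-2-methoxy-3-methylbutanoate
Product: 21 (2S,3R)-4-Ar-2-[(tert-butyldimethylsilyloxy)methyl]-2-methoxy-3-methylbutanal
Conditions: iBu2AlH (1.1 equiv), CH2Cl2, −78 °C; KNaC4H4O6 aq (potassium sodium tartrate)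
Reagents that add atoms: none
Why: Partial ester reduction should stop at the aldehyde because the tetrahedral aluminate is held by chelation to the α-methoxy group at −78 °C, and the quaternary α-carbon cannot epimerise.

Step 12
Reactants: 21 (2S,3R)-4-Ar-2-[(tert-butyldimethylsilyloxy)methyl]-2-methoxy-3-methylbutanal
Product: 22 (3R,4R)-1,1-dibromo-5-Ar-3-[(tert-butyldimethylsilyloxy)methyl]-3-methoxy-4-methylpent-1-ene
Conditions: CBr4, PPh3, Zn, CH2Cl2, rt
Reagents that add atoms: carbon tetrabromide, BrC(Br)(Br)Br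
Why: Corey–Fuchs dibromo-olefination (Wittig reaction of Ph3P=CBr2, generated with Zn so that no Ph3PBr2 attacks the silyl ethers) turns the non-enolisable aldehyde carbon C5 into the future alkyne carbon.

Step 13
Reactants: 22 (3R,4R)-1,1-dibromo-5-Ar-3-[(tert-butyldimethylsilyloxy)methyl]-3-methoxy-4-methylpent-1-ene; 23 pent-4-enal
Product: 25 (5RS,8R,9R)-10-Ar-8-[(tert-butyldimethylsilyloxy)methyl]-8-methoxy-9-methyldec-1-en-6-yn-5-ol, via lithium acetylide 24 (not isolated)
Conditions: nBuLi (2.1 equiv), THF, −78 °C; then 23, −78 → 0 °C; NH4Cl aq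
Reagents that add atoms: none
Why: Bromine–lithium exchange and Fritsch–Buttenberg–Wiechell rearrangement give the lithium acetylide (second stage of the Corey–Fuchs sequence), which adds 1,2 to pent-4-enal and joins C6 to C1; the carbinol centre forms unselectively and is removed by oxidation in step 15.

Step 14
Reactants: 25 (5RS,8R,9R)-10-Ar-8-[(tert-butyldimethylsilyloxy)methyl]-8-methoxy-9-methyldec-1-en-6-yn-5-ol
Product: 26 (5RS,8R,9R)-10-Ar-8-(hydroxymethyl)-8-methoxy-9-methyldec-1-en-6-yn-5-ol
Conditions: camphorsulfonic acid (cat.), MeOH/CH2Cl2, 0 °C → rt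
Reagents that add atoms: none
Why: Acid-catalysed methanolysis should remove the alkyl silyl ether selectively, since the aryl silyl ether oxygen is far less basic and is cleaved much more slowly under acid.

Step 15
Reactants: 26 (5RS,8R,9R)-10-Ar-8-(hydroxymethyl)-8-methoxy-9-methyldec-1-en-6-yn-5-ol
Product: 27 (2R)-2-[(2R)-1-Ar-propan-2-yl]-2-methoxy-5-oxonon-8-en-3-ynal
Conditions: Dess–Martin periodinane (3 equiv), NaHCO3, CH2Cl2, 0 °C → rt
Reagents that add atoms: none
Why: Dess–Martin oxidation converts the primary alcohol into the C3 aldehyde and the propargylic alcohol into the ynone in one operation, and the only stereocentre next to a new carbonyl is quaternary.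

Step 16
Reactants: 27 (2R)-2-[(2R)-1-Ar-propan-2-yl]-2-methoxy-5-oxonon-8-en-3-ynal
Product: 30 (4S)-4-[(2R)-1-(4-hydroxy-3-methoxyphenyl)propan-2-yl]-4,5-dimethoxy-2-(prop-2-en-1-yl)cyclohexa-2,5-dien-1-one (target), via silylated methoxy enone aldehyde 28 (not isolated), via phenolic methoxy enone aldehyde 29 (not isolated)
Conditions: NaOMe (3 equiv), MeOH (0.01 M), 3 Å molecular sieves, 0 → 40 °C; NH4Cl aq
Reagents that add atoms: sodium methoxide, [Na+].[O-]C
Why: Conjugate addition of methoxide to the ynone puts the methoxy group on C5 and nowhere else, reversible methoxide addition interconverts the enone geometries so that the isomer with C1 cis to C4 is drained by intramolecular aldol condensation of the C2 enolate with the C3 aldehyde (six-membered ring, E1cB dehydration), and the same medium methanolyses the aryl silyl ether; C4 and C7 are not enolisable and keep their configuration.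

**Compound list**

1 | 1-(4-hydroxy-3-methoxyphenyl)ethanone (acetovanillone) | CC(=O)c1ccc(O)c(OC)c1 | starting material
2 | 1-[4-(tert-butyldimethylsilyloxy)-3-methoxyphenyl]ethanone | CC(=O)c1ccc(O[Si](C)(C)C(C)(C)C)c(OC)c1 | intermediate
3 | methyl bromoacetate | COC(=O)CBr | starting material
4 | lithium 1-Ar-ethen-1-olate | [Li+].[O-]C(=C)c1ccc(O[Si](C)(C)C(C)(C)C)c(OC)c1 | intermediate
5 | methyl 4-Ar-4-oxobutanoate | COC(=O)CCC(=O)c1ccc(O[Si](C)(C)C(C)(C)C)c(OC)c1 | intermediate
6 | methyl (4S)-4-Ar-4-hydroxybutanoate | COC(=O)CC[C@H](O)c1ccc(O[Si](C)(C)C(C)(C)C)c(OC)c1 | intermediate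
7 | (5S)-5-Ar-dihydrofuran-2(3H)-one | O=C1CC[C@@H](c2ccc(O[Si](C)(C)C(C)(C)C)c(OC)c2)O1 | intermediate
8 | sodium (5S)-5-Ar-4,5-dihydrofuran-2-olate | [Na+].[O-]C1=CC[C@@H](c2ccc(O[Si](C)(C)C(C)(C)C)c(OC)c2)O1 | intermediate
9 | (3RS,5S)-5-Ar-3-hydroxydihydrofuran-2(3H)-one | O=C1O[C@H](c2ccc(O[Si](C)(C)C(C)(C)C)c(OC)c2)CC1O | intermediate
10 | (3RS,5S)-5-Ar-3-methoxydihydrofuran-2(3H)-one | O=C1O[C@H](c2ccc(O[Si](C)(C)C(C)(C)C)c(OC)c2)CC1OC | intermediate
11 | lithium (5S)-5-Ar-3-methoxy-4,5-dihydrofuran-2-olate | [Li+].[O-]C1=C(OC)C[C@@H](c2ccc(O[Si](C)(C)C(C)(C)C)c(OC)c2)O1 | intermediate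
12 | (3RS,5S)-5-Ar-3-methoxy-3-(phenylselanyl)dihydrofuran-2(3H)-one | O=C1O[C@H](c2ccc(O[Si](C)(C)C(C)(C)C)c(OC)c2)CC1(OC)[Se]c1ccccc1 | intermediate
13 | (5S)-5-Ar-3-methoxyfuran-2(5H)-one | COC1=C[C@@H](c2ccc(O[Si](C)(C)C(C)(C)C)c(OC)c2)OC1=O | intermediate
14 | lithium dimethylcuprate | [Li+].C[Cu-]C | starting material (reagent, generated in the flask from MeLi and CuI)
15 | formaldehyde | C=O | starting material
16 | lithium (4R,5S)-5-Ar-3-methoxy-4-methyl-4,5-dihydrofuran-2-olate | [Li+].[O-]C1=C(OC)[C@H](C)[C@@H](c2ccc(O[Si](C)(C)C(C)(C)C)c(OC)c2)O1 | intermediate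
17 | (3S,4R,5S)-5-Ar-3-(hydroxymethyl)-3-methoxy-4-methyldihydrofuran-2(3H)-one | O=C1O[C@H](c2ccc(O[Si](C)(C)C(C)(C)C)c(OC)c2)[C@@H](C)[C@]1(OC)CO | intermediate
18 | (3S,4R,5S)-5-Ar-3-[(tert-butyldimethylsilyloxy)methyl]-3-methoxy-4-methyldihydrofuran-2(3H)-one | O=C1O[C@H](c2ccc(O[Si](C)(C)C(C)(C)C)c(OC)c2)[C@@H](C)[C@]1(OC)CO[Si](C)(C)C(C)(C)C | intermediate
19 | (2S,3R)-4-Ar-2-[(tert-butyldimethylsilyloxy)methyl]-2-methoxy-3-methylbutanoic acid | OC(=O)[C@@](OC)(CO[Si](C)(C)C(C)(C)C)[C@H](C)Cc1ccc(O[Si](C)(C)C(C)(C)C)c(OC)c1 | intermediate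
20 | methyl (2S,3R)-4-Ar-2-[(tert-butyldimethylsilyloxy)methyl]-2-methoxy-3-methylbutanoate | COC(=O)[C@@](OC)(CO[Si](C)(C)C(C)(C)C)[C@H](C)Cc1ccc(O[Si](C)(C)C(C)(C)C)c(OC)c1 | intermediate
21 | (2S,3R)-4-Ar-2-[(tert-butyldimethylsilyloxy)methyl]-2-methoxy-3-methylbutanal | O=C[C@@](OC)(CO[Si](C)(C)C(C)(C)C)[C@H](C)Cc1ccc(O[Si](C)(C)C(C)(C)C)c(OC)c1 | intermediate
22 | (3R,4R)-1,1-dibromo-5-Ar-3-[(tert-butyldimethylsilyloxy)methyl]-3-methoxy-4-methylpent-1-ene | BrC(Br)=C[C@@](OC)(CO[Si](C)(C)C(C)(C)C)[C@H](C)Cc1ccc(O[Si](C)(C)C(C)(C)C)c(OC)c1 | intermediate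
23 | pent-4-enal | C=CCCC=O | starting material
24 | lithium (3R,4R)-5-Ar-3-[(tert-butyldimethylsilyloxy)methyl]-3-methoxy-4-methylpent-1-yn-1-ide | [Li+].[C-]#C[C@@](OC)(CO[Si](C)(C)C(C)(C)C)[C@H](C)Cc1ccc(O[Si](C)(C)C(C)(C)C)c(OC)c1 | intermediate
25 | (5RS,8R,9R)-10-Ar-8-[(tert-butyldimethylsilyloxy)methyl]-8-methoxy-9-methyldec-1-en-6-yn-5-ol | C=CCCC(O)C#C[C@@](OC)(CO[Si](C)(C)C(C)(C)C)[C@H](C)Cc1ccc(O[Si](C)(C)C(C)(C)C)c(OC)c1 | intermediate
26 | (5RS,8R,9R)-10-Ar-8-(hydroxymethyl)-8-methoxy-9-methyldec-1-en-6-yn-5-ol | C=CCCC(O)C#C[C@@](OC)(CO)[C@H](C)Cc1ccc(O[Si](C)(C)C(C)(C)C)c(OC)c1 | intermediate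
27 | (2R)-2-[(2R)-1-Ar-propan-2-yl]-2-methoxy-5-oxonon-8-en-3-ynal | C=CCCC(=O)C#C[C@@](OC)(C=O)[C@H](C)Cc1ccc(O[Si](C)(C)C(C)(C)C)c(OC)c1 | intermediate
28 | (2R,3E)-2-[(2R)-1-Ar-propan-2-yl]-2,3-dimethoxy-5-oxonona-3,8-dienal (forms with its 3Z isomer) | C=CCCC(=O)/C=C(/OC)[C@@](OC)(C=O)[C@H](C)Cc1ccc(O[Si](C)(C)C(C)(C)C)c(OC)c1 | intermediate
29 | (2R,3E)-2-[(2R)-1-(4-hydroxy-3-methoxyphenyl)propan-2-yl]-2,3-dimethoxy-5-oxonona-3,8-dienal (present as its sodium phenoxide) | C=CCCC(=O)/C=C(/OC)[C@@](OC)(C=O)[C@H](C)Cc1ccc(O)c(OC)c1 | intermediate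
30 | (4S)-4-[(2R)-1-(4-hydroxy-3-methoxyphenyl)propan-2-yl]-4,5-dimethoxy-2-(prop-2-en-1-yl)cyclohexa-2,5-dien-1-one | C=CCC1=C[C@@](OC)([C@H](C)Cc2ccc(O)c(OC)c2)C(OC)=CC1=O | target

**Step count and risks**

Total step count: 16. Longest linear sequence: 16 steps (1 → 30); compounds 3, 15 and 23 are bought and 14 is made in the flask.

Steps most likely to fail:

1. Step 7. The conjugate addition may be slow because the enoate carries a donor on its α-carbon. The enolate may deprotonate the acidic C5–H of unreacted 13 and erode configuration. Facial selectivity in the hydroxymethylation may be poor, since formaldehyde is small and the aryl group lies on the face that must be attacked. The aldolate may lose formaldehyde by retro-aldol cleavage. Fallback, from 13 and rejoining at 20, makes the two bonds in separate operations. Me2CuLi with Me3SiCl (THF, −78 °C) and aqueous work-up of the silyl ketene acetal would give (3RS,4R,5S)-5-Ar-3-methoxy-4-methyldihydrofuran-2(3H)-one F1. Its enolate (LiN(iPr)2, THF, −78 °C) would be alkylated with benzyl chloromethyl ether, a bulkier and irreversible electrophile that should enter anti to the C4 methyl group more cleanly, to give (3S,4R,5S)-3-[(benzyloxy)methyl]-5-Ar-3-methoxy-4-methyldihydrofuran-2(3H)-one F2. Hydrogenolysis (H2, Pd/C, EtOAc/AcOH) would remove the benzyl group and cleave the benzylic lactone C–O bond together to give (2S,3R)-4-Ar-2-(hydroxymethyl)-2-methoxy-3-methylbutanoic acid F3. Me3SiCHN2 would give methyl (2S,3R)-4-Ar-2-(hydroxymethyl)-2-methoxy-3-methylbutanoate F4, and silylation (tBuMe2SiCl, imidazole) returns to 20.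

2. Step 16. The enone geometries may not interconvert fast enough, leaving material with C1 trans to C4 uncyclised. Methoxide may cleave the formyl group from the quaternary carbon (retro-Claisen-type deformylation). Hydroxide released in the dehydration may hydrolyse the vinylogous ester and so lose the regiochemical definition of the C5 ether. Fallback, from 27 and rejoining at 30, separates the events and closes the ring without a nucleophilic base. PBu3-catalysed addition of methanol (MeOH/CH2Cl2, rt) to the ynone would give 28 as an isolated mixture of geometric isomers with the aryl silyl ether intact. TiCl4 and Et3N (CH2Cl2, −78 → 0 °C) would then effect the intramolecular aldol addition, the Lewis acid bound to the vinylogous ester carbonyl lowering the C5=C6 rotation barrier so that both isomers feed the cyclisation, to give (4S,5RS,6RS)-5-hydroxy-3,4-dimethoxy-4-[(2R)-1-Ar-propan-2-yl]-6-(prop-2-en-1-yl)cyclohex-2-en-1-one F5. Mesylation (MsCl, Et3N) and elimination with DBU would give (4S)-4-[(2R)-1-Ar-propan-2-yl]-4,5-dimethoxy-2-(prop-2-en-1-yl)cyclohexa-2,5-dien-1-one F6, and Bu4NF buffered with AcOH (THF, 0 °C) removes the aryl silyl group to reach 30.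

3. Step 6. Selenium-derived oxidants may over-oxidise the electron-rich C3=C4 bond, and configuration at C5 may erode because its hydrogen becomes acidic once the butenolide exists. Fallback, from 9 and rejoining at 13, obtains the double bond by tautomerism instead of elimination. Dess–Martin oxidation of 9 would give the α-keto lactone, which exists as its enol (5S)-5-Ar-3-hydroxyfuran-2(5H)-one F7, and O-methylation of this acidic enol with ethereal CH2N2 under neutral conditions gives 13.

Further compounds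
F1 | step 7 | (3RS,4R,5S)-5-Ar-3-methoxy-4-methyldihydrofuran-2(3H)-one | O=C1O[C@H](c2ccc(O[Si](C)(C)C(C)(C)C)c(OC)c2)[C@@H](C)C1OC
F2 | step 7 | (3S,4R,5S)-3-[(benzyloxy)methyl]-5-Ar-3-methoxy-4-methyldihydrofuran-2(3H)-one | O=C1O[C@H](c2ccc(O[Si](C)(C)C(C)(C)C)c(OC)c2)[C@@H](C)[C@]1(OC)COCc1ccccc1
F3 | step 7 | (2S,3R)-4-Ar-2-(hydroxymethyl)-2-methoxy-3-methylbutanoic acid | OC(=O)[C@@](OC)(CO)[C@H](C)Cc1ccc(O[Si](C)(C)C(C)(C)C)c(OC)c1
F4 | step 7 | methyl (2S,3R)-4-Ar-2-(hydroxymethyl)-2-methoxy-3-methylbutanoate | COC(=O)[C@@](OC)(CO)[C@H](C)Cc1ccc(O[Si](C)(C)C(C)(C)C)c(OC)c1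
F5 | step 16 | (4S,5RS,6RS)-5-hydroxy-3,4-dimethoxy-4-[(2R)-1-Ar-propan-2-yl]-6-(prop-2-en-1-yl)cyclohex-2-en-1-one | C=CCC1C(O)[C@@](OC)([C@H](C)Cc2ccc(O[Si](C)(C)C(C)(C)C)c(OC)c2)C(OC)=CC1=O
F6 | step 16 | (4S)-4-[(2R)-1-Ar-propan-2-yl]-4,5-dimethoxy-2-(prop-2-en-1-yl)cyclohexa-2,5-dien-1-one | C=CCC1=C[C@@](OC)([C@H](C)Cc2ccc(O[Si](C)(C)C(C)(C)C)c(OC)c2)C(OC)=CC1=O
F7 | step 6 | (5S)-5-Ar-3-hydroxyfuran-2(5H)-one | OC1=C[C@@H](c2ccc(O[Si](C)(C)C(C)(C)C)c(OC)c2)OC1=O
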